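**Retrosynthetic overview**
1. The target, (−)-epiafzelechin 3-O-gallate (2R,3R, 2,3-cis), comes from one hydrogenolysis of a perbenzylated all-cis flavan-4-ol 3-gallate: six benzyl ethers and the C4 hydroxyl are removed together (the leucoanthocyanidin → flavan-3-ol reduction).
2. That flavan-4-ol comes from asymmetric transfer hydrogenation of a 3-galloyloxyflavanone under dynamic kinetic resolution: C3 epimerises, and C3 and C4 are set cis to the C2 aryl (the flavanonol → leucoanthocyanidin reduction).
3. The flavanone comes from an enantioselective 6-endo oxa-Michael closure of ring C in a 2′-hydroxy-α-galloyloxychalcone. This is the plant's chalcone → flavanone cyclisation, run on a chalcone that already carries O3 and the gallate; it sets C2.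
4. The chalcone comes from aldol condensation of a phenacyl gallate with 4-benzyloxybenzaldehyde; the phenacyl gallate comes from the protected phloroacetophenone and tri-O-benzylgallic acid.
5. Ring order: rings A and B and the galloyl ring are bought as arenes; ring C is the only ring made (step 3).

Assumption: the three benzyl-protected building blocks (the acetophenone, the gallic acid and the benzaldehyde) are bought as catalogue compounds, and all phenacyl-ester and chalcone intermediates are handled in amber glass because they are light-sensitive.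

**Step 1**
Reactants: 1 1-[2,4-bis(benzyloxy)-6-hydroxyphenyl]ethan-1-one; 2 3,4,5-tris(benzyloxy)benzoic acid
Product: 4 2-[2,4-bis(benzyloxy)-6-hydroxyphenyl]-2-oxoethyl 3,4,5-tris(benzyloxy)benzoate, via alpha-bromoketone 3 (not isolated)
Conditions: CuBr2 (2.1 equiv), EtOAc/CHCl3 (1:1), reflux; filter, evaporate; then 2 (1.05 equiv), KHCO3 (1.5 equiv), DMF, 0 °C to rt
Reagents that add atoms: none
Why: King–Ostrum α-bromination, in which CuBr2 brominates the enolised side chain of an o-hydroxyaryl methyl ketone in preference to the ring, followed by SN2 phenacyl ester formation between the crude bromide and the carboxylate of 2 under bicarbonate, a base too weak to drive the competing closure to the benzofuran-3-one; no stereocentre is formed.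

**Step 2**
Reactants: 4 2-[2,4-bis(benzyloxy)-6-hydroxyphenyl]-2-oxoethyl 3,4,5-tris(benzyloxy)benzoate; 5 4-(benzyloxy)benzaldehyde
Product: 6 (Z)-1-[2,4-bis(benzyloxy)-6-hydroxyphenyl]-3-[4-(benzyloxy)phenyl]-1-oxoprop-2-en-2-yl 3,4,5-tris(benzyloxy)benzoate (the 2′-hydroxy-α-galloyloxychalcone)
Conditions: 5 (1.1 equiv), BF3·OEt2 (0.5 equiv), 1,4-dioxane, rt; cold aq. NaHCO3 work-up
Reagents that add atoms: none
Why: Lewis-acid-mediated Claisen–Schmidt (crossed aldol) condensation, in which BF3 enolises the ketone toward its only CH2 and activates the aldehyde, the base-free medium spares the ester that hydroxide would cleave, and loss of water through the 4-benzyloxybenzylic cation gives the Z enol ester with the aryl trans to the aroyl group; no stereocentre is formed.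

**Step 3**
Reactants: 6 (Z)-2′-hydroxy-α-galloyloxychalcone (hexabenzyl)
Product: 7 (2R,3R)-5,7-bis(benzyloxy)-2-[4-(benzyloxy)phenyl]-4-oxochroman-3-yl 3,4,5-tris(benzyloxy)benzoate (2,3-trans flavanone 3-gallate)
Conditions: 9-epi-quinine- or 9-epi-quinidine-derived N-[3,5-bis(trifluoromethyl)phenyl]thiourea (10 mol %, the pseudoenantiomer that furnishes 2R), toluene, 4 Å MS, −20 °C to 0 °C
Reagents that add atoms: none
Why: Proposed new method: the quinuclidine nitrogen deprotonates the 2′-phenol while the thiourea binds the ketone and the neighbouring ester carbonyl of the α-acyloxy enone in a two-point array, so the phenoxide adds 6-endo to one face of the β-carbon and sets C2 as R (the spatial arrangement chalcone isomerase produces); C3 is protonated afterwards and settles as the trans epimer, which is of no consequence because C3 is reset in step 4; the closest known reaction type is the bifunctional cinchona-thiourea-catalysed intramolecular oxa-Michael cyclisation of α-alkoxycarbonyl-2′-hydroxychalcones to flavanones; the facial sense seen in the first run settles which pseudoenantiomer of the catalyst is used.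

**Step 4**
Reactants: 7 (2R,3R)-5,7-bis(benzyloxy)-2-[4-(benzyloxy)phenyl]-4-oxochroman-3-yl 3,4,5-tris(benzyloxy)benzoate
Product: 9 (2R,3R,4R)-5,7-bis(benzyloxy)-2-[4-(benzyloxy)phenyl]-4-hydroxychroman-3-yl 3,4,5-tris(benzyloxy)benzoate (2,3-cis-3,4-cis), via cis-ketone epimer 8 (not isolated)
Conditions: RuCl[(S,S)-TsDPEN](p-cymene) (2 mol %), HCO2H/Et3N (1:1), DMF, 40 °C
Reagents that add atoms: none
Why: Noyori–Ikariya asymmetric transfer hydrogenation under dynamic kinetic resolution, in which C3 (alpha to the ketone and bearing the acyloxy group) epimerises through the enol in the amine/formate medium and the (S,S) catalyst delivers hydride to the C4 face anti to both the C2 aryl and the C3 ester, a matched case only for the 2,3-cis epimer, so C3 (R) and C4 (R) are set all-cis while C2 is untouched (any (2S) material is mismatched and is left behind).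

**Step 5**
Reactants: 9 (2R,3R,4R)-5,7-bis(benzyloxy)-2-[4-(benzyloxy)phenyl]-4-hydroxychroman-3-yl 3,4,5-tris(benzyloxy)benzoate
Product: 11 (2R,3R)-5,7-dihydroxy-2-(4-hydroxyphenyl)chroman-3-yl 3,4,5-trihydroxybenzoate, via debenzylated flavan-4-ol 10 (not isolated)
Conditions: H2 (3 bar), Pd(OH)2/C, THF/MeOH (1:1), AcOH (2 vol %), rt
Reagents that add atoms: none
Why: Heterogeneous hydrogenolysis, in which Pd(OH)2/H2 cleaves the six benzyl ethers and then removes the C4 hydroxyl, benzylic to the free phloroglucinol ring and lost through its quinone methide (the laboratory counterpart of the leucoanthocyanidin → flavan-3-ol reduction), while C2 and C3 are not touched and the non-benzylic secondary gallate ester stays.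

**Compound list**
1 | 1-[2,4-bis(benzyloxy)-6-hydroxyphenyl]ethan-1-one | CC(=O)c1c(O)cc(OCc2ccccc2)cc1OCc1ccccc1 | starting material
2 | 3,4,5-tris(benzyloxy)benzoic acid | OC(=O)c1cc(OCc2ccccc2)c(OCc2ccccc2)c(OCc2ccccc2)c1 | starting material
3 | 1-[2,4-bis(benzyloxy)-6-hydroxyphenyl]-2-bromoethan-1-one | O=C(CBr)c1c(O)cc(OCc2ccccc2)cc1OCc1ccccc1 | intermediate
4 | 2-[2,4-bis(benzyloxy)-6-hydroxyphenyl]-2-oxoethyl 3,4,5-tris(benzyloxy)benzoate | O=C(COC(=O)c1cc(OCc2ccccc2)c(OCc2ccccc2)c(OCc2ccccc2)c1)c1c(O)cc(OCc2ccccc2)cc1OCc1ccccc1 | intermediate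
5 | 4-(benzyloxy)benzaldehyde | O=Cc1ccc(OCc2ccccc2)cc1 | starting material
6 | (Z)-1-[2,4-bis(benzyloxy)-6-hydroxyphenyl]-3-[4-(benzyloxy)phenyl]-1-oxoprop-2-en-2-yl 3,4,5-tris(benzyloxy)benzoate | O=C(c1c(O)cc(OCc2ccccc2)cc1OCc1ccccc1)/C(OC(=O)c1cc(OCc2ccccc2)c(OCc2ccccc2)c(OCc2ccccc2)c1)=C/c1ccc(OCc2ccccc2)cc1 | intermediate
7 | (2R,3R)-5,7-bis(benzyloxy)-2-[4-(benzyloxy)phenyl]-4-oxochroman-3-yl 3,4,5-tris(benzyloxy)benzoate (2,3-trans) | O=C1[C@H](OC(=O)c2cc(OCc3ccccc3)c(OCc3ccccc3)c(OCc3ccccc3)c2)[C@@H](c2ccc(OCc3ccccc3)cc2)Oc2cc(OCc3ccccc3)cc(OCc3ccccc3)c12 | intermediate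
8 | (2R,3S)-5,7-bis(benzyloxy)-2-[4-(benzyloxy)phenyl]-4-oxochroman-3-yl 3,4,5-tris(benzyloxy)benzoate (2,3-cis epimer of 7) | O=C1[C@@H](OC(=O)c2cc(OCc3ccccc3)c(OCc3ccccc3)c(OCc3ccccc3)c2)[C@@H](c2ccc(OCc3ccccc3)cc2)Oc2cc(OCc3ccccc3)cc(OCc3ccccc3)c12 | intermediate
9 | (2R,3R,4R)-5,7-bis(benzyloxy)-2-[4-(benzyloxy)phenyl]-4-hydroxychroman-3-yl 3,4,5-tris(benzyloxy)benzoate (all-cis) | O[C@H]1[C@@H](OC(=O)c2cc(OCc3ccccc3)c(OCc3ccccc3)c(OCc3ccccc3)c2)[C@@H](c2ccc(OCc3ccccc3)cc2)Oc2cc(OCc3ccccc3)cc(OCc3ccccc3)c12 | intermediate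
10 | (2R,3R,4R)-4,5,7-trihydroxy-2-(4-hydroxyphenyl)chroman-3-yl 3,4,5-trihydroxybenzoate | O[C@H]1[C@@H](OC(=O)c2cc(O)c(O)c(O)c2)[C@@H](c2ccc(O)cc2)Oc2cc(O)cc(O)c12 | intermediate
11 | (2R,3R)-5,7-dihydroxy-2-(4-hydroxyphenyl)chroman-3-yl 3,4,5-trihydroxybenzoate, (−)-epiafzelechin 3-O-gallate, CID467295 | O=C(O[C@@H]1Cc2c(O)cc(O)cc2O[C@@H]1c1ccc(O)cc1)c1cc(O)c(O)c(O)c1 | target

**Totals**
Total step count: 5. Longest linear sequence: 5 steps (1 → 4 → 6 → 7 → 9 → 11).

**Steps most likely to fail** (in route order; step 3 carries the highest risk)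

Step 2. The BF3-mediated condensation may stop at the aldol, close prematurely to racemic flavanone, or lose the ester. The fallback sets out from 1 and comes back to the route at 7; it adds the C3 oxygen and the gallate after ring closure instead of before, in the order the plant uses. Ketone 1 and aldehyde 5 are condensed under ordinary Claisen–Schmidt conditions (KOH, EtOH/THF, rt) to the plain chalcone (E)-1-[2,4-bis(benzyloxy)-6-hydroxyphenyl]-3-[4-(benzyloxy)phenyl]prop-2-en-1-one F1. The thiourea catalyst of step 3 (the pseudoenantiomer giving the same spatial arrangement at C2 as in 7) closes it to the flavanone (2S)-5,7-bis(benzyloxy)-2-[4-(benzyloxy)phenyl]chroman-4-one F2; a moderate ee is expected, to be raised by crystallisation and again by the catalyst-matched reduction of step 4. Enolisation with LiN(SiMe3)2 (THF, −78 °C) and oxidation with 2-(phenylsulfonyl)-3-phenyloxaziridine, anti to the C2 aryl, gives the trans flavanonol (2R,3R)-5,7-bis(benzyloxy)-2-[4-(benzyloxy)phenyl]-3-hydroxychroman-4-one F3. Esterification with acid 2 (EDC·HCl, DMAP, CH2Cl2) then gives 7.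

Step 3. The α-acyloxy enone is a weaker acceptor than the doubly activated chalcones this catalyst class is known for, so the closure may be slow or poorly selective; phenoxide-to-ester acyl transfer is a possible side path. The fallback sets out from 6 and comes back at 9; it moves the enantio-determining event from the ring closure to the reduction. Chalcone 6 is closed without stereocontrol (DABCO 20 mol %, toluene, 40 °C) to the racemic 2,3-trans ketone rac-5,7-bis(benzyloxy)-2-[4-(benzyloxy)phenyl]-4-oxochroman-3-yl 3,4,5-tris(benzyloxy)benzoate F4. This is reduced with the ruthenium catalyst of step 4 in HCO2H/DBU. There the C2 antipodes interconvert by ring opening to 6 and re-closure while C3 epimerises, and only the (2R) cis ketone 8 is matched with the catalyst, so both centres are resolved dynamically. If C2 does not equilibrate, the same reaction runs as a kinetic resolution and the unreacted (2S) ketone is recycled with DBU. Either way the product is 9.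

Step 4. C3 may epimerise too slowly, the electron-rich 5,7-dioxygenated ketone may be reduced sluggishly, or the gallate may migrate to the new cis C4 hydroxyl. The fallback sets out from 7 and comes back at 11; it sets C3 by hydrogenating an enol ester instead of by hydride delivery to a ketone. Ketone 7 is reduced (NaBH4, CeCl3·7H2O, MeOH/THF, −40 °C) to the flavan-4-ol (2R,3S)-5,7-bis(benzyloxy)-2-[4-(benzyloxy)phenyl]-4-hydroxychroman-3-yl 3,4,5-tris(benzyloxy)benzoate F5 (C4 epimer mixture). Acid-catalysed dehydration (camphorsulfonic acid 5 mol %, 4 Å MS, toluene, 50 °C) through the C4 benzylic cation gives the enol ester (2R)-5,7-bis(benzyloxy)-2-[4-(benzyloxy)phenyl]-2H-chromen-3-yl 3,4,5-tris(benzyloxy)benzoate F6. Hydrogenation (H2, Pd(OH)2/C, THF/MeOH) adds hydrogen to the C3=C4 bond anti to the C2 aryl, which gives the 2,3-cis ester, and removes the benzyl groups in the same operation, giving 11.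

**Further compounds**
F1 | step 2 | (E)-1-[2,4-bis(benzyloxy)-6-hydroxyphenyl]-3-[4-(benzyloxy)phenyl]prop-2-en-1-one | O=C(/C=C/c1ccc(OCc2ccccc2)cc1)c1c(O)cc(OCc2ccccc2)cc1OCc1ccccc1
F2 | step 2 | (2S)-5,7-bis(benzyloxy)-2-[4-(benzyloxy)phenyl]chroman-4-one | O=C1C[C@@H](c2ccc(OCc3ccccc3)cc2)Oc2cc(OCc3ccccc3)cc(OCc3ccccc3)c12
F3 | step 2 | (2R,3R)-5,7-bis(benzyloxy)-2-[4-(benzyloxy)phenyl]-3-hydroxychroman-4-one | O=C1[C@H](O)[C@@H](c2ccc(OCc3ccccc3)cc2)Oc2cc(OCc3ccccc3)cc(OCc3ccccc3)c12
F4 | step 3 | rac-5,7-bis(benzyloxy)-2-[4-(benzyloxy)phenyl]-4-oxochroman-3-yl 3,4,5-tris(benzyloxy)benzoate (racemic, 2,3-trans; no descriptors because both antipodes are present) | O=C1C(OC(=O)c2cc(OCc3ccccc3)c(OCc3ccccc3)c(OCc3ccccc3)c2)C(c2ccc(OCc3ccccc3)cc2)Oc2cc(OCc3ccccc3)cc(OCc3ccccc3)c12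
F5 | step 4 | (2R,3S)-5,7-bis(benzyloxy)-2-[4-(benzyloxy)phenyl]-4-hydroxychroman-3-yl 3,4,5-tris(benzyloxy)benzoate (C4 epimer mixture) | OC1[C@H](OC(=O)c2cc(OCc3ccccc3)c(OCc3ccccc3)c(OCc3ccccc3)c2)[C@@H](c2ccc(OCc3ccccc3)cc2)Oc2cc(OCc3ccccc3)cc(OCc3ccccc3)c12
F6 | step 4 | (2R)-5,7-bis(benzyloxy)-2-[4-(benzyloxy)phenyl]-2H-chromen-3-yl 3,4,5-tris(benzyloxy)benzoate | C1=C(OC(=O)c2cc(OCc3ccccc3)c(OCc3ccccc3)c(OCc3ccccc3)c2)[C@@H](c2ccc(OCc3ccccc3)cc2)Oc2cc(OCc3ccccc3)cc(OCc3ccccc3)c12
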